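- Late in the eta run, G (the bis adduct of X with the reagent D) fell from 62.5% at 4.00 min to 45.5% at 12.0 min, and that late fall was what I reckoned from.

in all of them: X 0.40 M

| charge | D | remark | time |
|---|---|---|---|
| epsilon | 0.29 M | run made earlier |  |
| eta | 1.5 M | run made earlier |  |
| maple | 1.00 M |  | 25 min |
| larch | 0.200 M |  | 25 min |

| run | time / min | G / % |
|---|---|---|
| epsilon | 2.50 | 9.4 |
| epsilon | 5.00 | 13.2 |
| epsilon | 8.00 | 13.0 |
| epsilon | 10.0 | 12.8 |
| epsilon | 12.0 | 13.7 |
| eta | 1.00 | 49.6 |
| eta | 2.00 | 63.7 |
| eta | 4.00 | 62.5 |
| eta | 6.00 | 57.7 |
| eta | 12.0 | 45.5 |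

(readings scatter by 1 percentage point)

- the numbers in the tables scatter with a standard deviation of 1 percentage point

* which of these holds the largest part of the X at the end of maple (G / L / Q / X)
* which of these holds the largest part of the X at the end of larch (G / L / Q / X)
* G at the end of maple, in percent of the X charged

- G costs two D per X, so I called the D beyond that the spare D: 0.700 M in eta and 0.200 M in maple.
- I treated the late fall as pseudo-first-order in G at a given D, and dividing its logarithmic rate by eta's spare D gave the fade constant, the fractional loss of G per minute per molar of D, read as 0.0567 M⁻¹ min⁻¹.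
- I took eta's reading of 63.7% at 2.00 min as the large term for maple and computed only the correction.
- With no fade, my reckoning kept maple's G at that reading. With the full spare D acting for the full 25 min, my reckoning came to 48.0%. I expected the spare D to shrink as it was used, so I committed to the middle, 55.8%, with G the largest part.
- In larch, D could reach half of the X, which made D the limiting reagent, and I named X the largest part.
- The forecast named G for maple and X for larch, and gave 73% for G: “Integrating by hand gives L about 25%, Q about 1%, G about 73%.” That stood 17 points above my figure.

    X + D → Q (k = 0.0390 M⁻¹ s⁻¹)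
    D + Q → G (k = 0.0330 M⁻¹ s⁻¹)
    D + G → L (k = 0.00160 M⁻¹ s⁻¹)
    G ⇌ Z (K = 0.340, k = 0.0220 s⁻¹)

- Maple ended with 56.9% of G, and the forecast was 16 points too high, though both of its choices, G and X, were right. Beside G and L, maple held Z, 19.4% at 25.0 min. At 10.0 min a reading of maple gave G 63.9% with D at 15.8% of its charge, and by 25.0 min D stood at 10.5%. The mean of those two D values is 0.131 M, and the fade constant applied to it over those 15.0 min reckons G at 57.1%.

The runs were generated by integration with constants of no real substance.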